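## Retrosynthetic overview

1. Last bond: the quinone C2–N bond, made by a new silyl-imidate N-quinonylation of the primary (2Z,4E)-dienamide (saliniketal A) with a 2-bromonaphthoquinone carboxylic acid.
2. Dienamide ⇐ Still–Gennari olefination and cross-metathesis of a C4–C17 vinyl diol; its 2,8-dioxabicyclo[3.2.1]octane ⇐ double C–O ketalization of an 11,13-anti diol methyl ketone (anti-aldol, decarboxylative Stetter, Evans–Saksena).
3. C6–C10 stereopentad ⇐ iridium-catalysed double crotylation of 2-methylpropane-1,3-diol; the two vinyl termini are told apart by iodoetherification.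
4. Bromonaphthoquinone acid ⇐ Diels–Alder reaction of 2,6-dibromobenzoquinone with a bis-silyloxy diene from dimethyl 3-oxopentanedioate, then ester cleavage.
5. Ring order: temporary oxane (opened again later) → both rings of the dioxabicyclooctane in one operation → benzo ring of the naphthoquinone (separate branch); the final coupling forms no ring.

Assumption: the (S)-SEGPHOS-derived iridium catalyst is taken to give the (3S,4S,6S,7S) diol of step 1; if the facial sense is the opposite, the (R)-ligand is used.
Locants C1–C17 in names follow the target side chain (C1 amide carbon, C16 ketal carbon, C17 its methyl).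

## Route

Step 1
Reactants: 1 2-methylpropane-1,3-diol; 2 but-3-en-2-yl acetate (racemic)
Product: 3 (3S,4S,6S,7S)-3,5,7-trimethylnona-1,8-diene-4,6-diol
Conditions: 2 (4 equiv), π-allyl iridium C,O-benzoate complex preformed from [Ir(cod)Cl]2, (S)-SEGPHOS, 4-cyano-3-nitrobenzoic acid and allyl acetate (5 mol %), K3PO4 (2 equiv), H2O (10 equiv), THF, 70 °C
Reagents that add atoms: none
Why: Krische transfer-hydrogenative double anti-crotylation from the alcohol oxidation level: each CH2OH is dehydrogenated and trapped by the (E)-σ-crotyliridium through a closed chair, so the catalyst sets C6/C7 and C9/C10 (all S, both Me/OH anti, the two carbinols 1,3-anti) in one operation.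

Step 2
Reactants: 3 (3S,4S,6S,7S)-3,5,7-trimethylnona-1,8-diene-4,6-diol
Product: 4 iodo ether 6-(but-3-en-2-yl)-2-(iodomethyl)-3,5-dimethyloxan-4-ol (O9 to C5 closure; 2,6-cis; only the 3-methyl axial)
Conditions: I2 (1.3 equiv), NaHCO3 (3 equiv), MeCN, 0 °C
Reagents that add atoms: iodine, II
Why: Kinetic 6-exo iodoetherification: only the hydroxyl anti to the central methyl (O9) reaches the distal alkene through a chair with one axial methyl, whereas closure by the other hydroxyl would need a 1,3-diaxial Me/Me pair, so the two near-equivalent termini are differentiated and the C4=C5 alkene and O9 are masked together (the new C5 centre is erased in step 6).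

Step 3
Reactants: 4 iodo ether
Product: 5 2-[4-hydroxy-6-(iodomethyl)-3,5-dimethyloxan-2-yl]propanal (C11 aldehyde)
Conditions: OsO4 (2 mol %), NaIO4 (4 equiv), 2,6-lutidine (2 equiv), dioxane/H2O 3:1, rt; used crude
Reagents that add atoms: osmium tetroxide, O=[Os](=O)(=O)=O (oxygen carrier, reoxidised by sodium periodate, [Na+].[O-]I(=O)(=O)=O)
Why: Lemieux–Johnson cleavage of the only remaining alkene under lutidine buffering gives the α-methyl aldehyde without epimerising C10 and leaves the primary iodide untouched.

Step 4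
Reactants: 5 C11 aldehyde; 6 pent-1-en-3-one
Product: 8 anti-aldol adduct (C11 hydroxyl, C12 methyl, C13 ketone, C14=C15 vinyl), via boron enolate 7 (not isolated)
Conditions: 6 (3 equiv), (c-C6H11)2BCl (3.5 equiv), Et3N (4 equiv), Et2O, −78 → 0 °C; then 5, −78 → −20 °C; MeOH, pH 7 buffer, SiO2 (no peroxide work-up)
Reagents that add atoms: none
Why: Paterson boron anti-aldol: the ketone can enolise only on its ethyl side, the dicyclohexylboron (E)-enolate reacts through a Zimmerman–Traxler chair (11,12-anti) and adds to the α-methyl aldehyde with Felkin–Anh selectivity (10,11-syn); excess reagent borylates the free C7 hydroxyl transiently.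

Step 5
Reactants: 8 anti-aldol adduct; 9 pyruvic acid
Product: 10 C13,C16-diketone (β-hydroxy 1,4-diketone)
Conditions: 9 (3 equiv), i-Pr2NEt (3 equiv), 3-benzyl-5-(2-hydroxyethyl)-4-methylthiazolium chloride (20 mol %), EtOH/1,4-dioxane 1:1, 60 °C
Reagents that add atoms: none
Why: Decarboxylative Stetter reaction: the thiazol-2-ylidene adds to the keto group of pyruvate, loss of CO2 gives the Breslow intermediate (an acetyl anion equivalent), and this adds 1,4 to the unhindered vinyl ketone, forming the C15–C16 bond and delivering the C16 methyl ketone; the hindered amine is returned as each pyruvate is consumed and the ammonium pyruvate buffer keeps the medium near neutral, so C11 and C12 are not touched.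

Step 6
Reactants: 10 C13,C16-diketone
Product: 13 vinyl diol (C4=C5 alkene, C7 and C9 hydroxyls, 1,4-dimethyl-2,8-dioxabicyclo[3.2.1]octan-3-yl at C10), via anti-diol ketone 11 (not isolated), via iodo ketal 12 (not isolated)
Conditions: Me4NBH(OAc)3 (6 equiv), MeCN/AcOH 1:1, −30 °C; camphorsulfonic acid (20 mol %), rt; then Zn (10 equiv), rt
Reagents that add atoms: none
Why: Evans–Saksena reduction delivers hydride intramolecularly from the boron bound to the C11 hydroxyl to give the 11,13-anti diol (sets C13) and spares the remote methyl ketone; acid then closes the diol and ketone to the thermodynamic all-equatorial bicyclic ketal (two C–O bonds, ketal carbon fixed by the bicycle), and Zn in the same acetic acid medium opens the β-iodo ether reductively to release the C4=C5 vinyl group and the C9 hydroxyl.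

Step 7
Reactants: 13 vinyl diol; 14 (E)-but-2-enal
Product: 15 (E)-enal (C3 aldehyde, C4=C5 E)
Conditions: 14 (10 equiv), second-generation Hoveyda–Grubbs catalyst (5 mol %), CH2Cl2, 40 °C
Reagents that add atoms: none
Why: Olefin cross-metathesis of the monosubstituted alkene with excess crotonaldehyde gives the (E)-enal under thermodynamic control, with free hydroxyls and the ketal inert to the ruthenium carbene.

Step 8
Reactants: 15 (E)-enal; 16 ethyl 2-[bis(2,2,2-trifluoroethoxy)phosphoryl]propanoate
Product: 17 ethyl (2Z,4E)-dienoate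
Conditions: 16 (1.5 equiv), KN(SiMe3)2 (1.45 equiv), 18-crown-6 (5 equiv), THF, −78 °C
Reagents that add atoms: none
Why: Still–Gennari olefination: the bis(trifluoroethyl)phosphonate anion adds to the enal and the oxaphosphetane collapses under kinetic control to the (2Z)-trisubstituted alkene, the stabilised anion being too weak a base to deprotonate the free hydroxyls.

Step 9
Reactants: 17 ethyl (2Z,4E)-dienoate
Product: 18 (2Z,4E)-dienamide (saliniketal A)
Conditions: Me3Al (8 equiv), NH4Cl (8 equiv), toluene, 0 → 50 °C; cold 0.5 M HCl quench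
Reagents that add atoms: ammonium chloride, [NH4+].[Cl-]
Why: Weinreb aminolysis with the chloro(methyl)aluminium amide formed in the flask converts the ester into the primary amide without disturbing the (2Z,4E)-diene or the ketal.

Step 10
Reactants: 19 dimethyl 3-oxopentanedioate
Product: 20 dimethyl 2-methyl-3-oxopentanedioate (racemic)
Conditions: MeI (1.0 equiv), K2CO3 (1.1 equiv), acetone, 0 °C → rt
Reagents that add atoms: iodomethane, CI
Why: C-alkylation of the doubly activated methylene of the β-keto diester with one equivalent of iodomethane gives the mono-methyl compound, separated from a little dimethylated material.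

Step 11
Reactants: 20 dimethyl 2-methyl-3-oxopentanedioate
Product: 21 methyl 5-methoxy-4-methyl-3,5-bis(trimethylsilyloxy)penta-2,4-dienoate
Conditions: Me3SiOTf (2.3 equiv), Et3N (2.6 equiv), Et2O, 0 °C → rt; used crude
Reagents that add atoms: trimethylsilyl trifluoromethanesulfonate, C[Si](C)(C)OS(=O)(=O)C(F)(F)F
Why: Double soft enolisation and O-silylation (Chan/Brassard-type diene preparation): the ketone is silylated towards the unsubstituted CH2 and the remaining CH(Me)CO2Me becomes the silyl ketene acetal.

Step 12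
Reactants: 21 bis-silyloxy diene; 22 2,6-dibromo-1,4-benzoquinone
Product: 24 methyl 6-bromo-2,4-dihydroxy-3-methyl-5,8-dioxo-5,8-dihydronaphthalene-1-carboxylate, via cycloadduct 23 (not isolated)
Conditions: 21 (1.5 equiv), CH2Cl2, −40 °C → rt; then SiO2, 1 M HCl/THF, rt
Reagents that add atoms: none
Why: Brassard-type Diels–Alder reaction and aromatisation: the nucleophilic CH terminus of the diene bonds to the unhalogenated quinone carbon and the ketene-acetal carbon to a C–Br carbon, so loss of HBr and MeOH puts the peri hydroxyl next to the carbonyl flanked by the surviving C–Br, which is where nitrogen is needed.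

Step 13
Reactants: 24 bromonaphthoquinone methyl ester
Product: 25 6-bromo-2,4-dihydroxy-3-methyl-5,8-dioxo-5,8-dihydronaphthalene-1-carboxylic acid
Conditions: BBr3 (4 equiv), CH2Cl2, −78 °C → rt; H2O
Reagents that add atoms: none
Why: Lewis-acid ester cleavage: boron chelated between the ortho phenol and the ester carbonyl activates the methyl group for SN2 attack by bromide, and hydrolysis frees the hindered salicylic-type acid without exposing the bromoquinone to base.

Step 14
Reactants: 18 (2Z,4E)-dienamide (saliniketal A); 25 bromonaphthoquinone acid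
Product: 29 rifsaliniketal, via persilylated amide 26 (not isolated), via persilylated bromoquinone 27 (not isolated), via silylated coupling product 28 (not isolated)
Conditions: 25 (1.2 equiv), N,O-bis(trimethylsilyl)trifluoroacetamide (8 equiv per partner), MeCN, 60 °C, then volatiles removed in vacuo; Me3SiOTf (10 mol %), CH2Cl2, −20 °C → rt; MeOH, aq. citric acid, rt
Reagents that add atoms: none
Why: Proposed new method: a silyl-triflate-catalysed aza-Mukaiyama–Michael addition–elimination (vinylogous N-acylation) in which the N,O-bis(trimethylsilyl) imidate of the primary amide, a neutral nitrogen nucleophile, adds to the bromine-bearing C2 of the silyl-activated 2-bromoquinone (a vinylogous acyl bromide) and the adduct expels bromide as Me3SiBr, so ipso substitution is the only irreversible path and fixes the nitrogen next to the carbonyl peri to the hydroxyl, while all OH, phenol and CO2H groups are masked in the flask as silyl derivatives and freed on work-up; the closest known reactions are the Vorbrüggen (silyl-Hilbert–Johnson) N-glycosylation of persilylated amides, N-acylation of silyl imidates by acyl halides, and the addition–elimination of silyl ketene acetals to haloquinones.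

## Compound list

1 | 2-methylpropane-1,3-diol | CC(CO)CO | starting material
2 | but-3-en-2-yl acetate (racemic) | CC(OC(C)=O)C=C | starting material
3 | (3S,4S,6S,7S)-3,5,7-trimethylnona-1,8-diene-4,6-diol (central carbon not stereogenic) | C=C[C@H](C)[C@H](O)C(C)[C@@H](O)[C@@H](C)C=C | intermediate
4 | iodo ether, 6-(but-3-en-2-yl)-2-(iodomethyl)-3,5-dimethyloxan-4-ol (2,6-cis, 2,3-cis, 3,4-cis, 4,5-trans, 5,6-trans) | IC[C@@H]1[C@H](C)[C@H](O)[C@@H](C)[C@@H](O1)[C@@H](C)C=C | intermediate
5 | 2-[4-hydroxy-6-(iodomethyl)-3,5-dimethyloxan-2-yl]propanal (C11 aldehyde) | IC[C@@H]1[C@H](C)[C@H](O)[C@@H](C)[C@@H](O1)[C@@H](C)C=O | intermediate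
6 | pent-1-en-3-one | CCC(=O)C=C | starting material
7 | dicyclohexylboron (E)-enolate of pent-1-en-3-one (not isolated) | C/C=C(/OB(C1CCCCC1)C1CCCCC1)C=C | intermediate
8 | anti-aldol adduct (C11 OH, C12 Me, C13 ketone, C14=C15 vinyl) | IC[C@@H]1[C@H](C)[C@H](O)[C@@H](C)[C@@H](O1)[C@@H](C)[C@H](O)[C@H](C)C(=O)C=C | intermediate
9 | pyruvic acid | CC(=O)C(=O)O | starting material
10 | C13,C16-diketone | IC[C@@H]1[C@H](C)[C@H](O)[C@@H](C)[C@@H](O1)[C@@H](C)[C@H](O)[C@H](C)C(=O)CCC(C)=O | intermediate
11 | 11,13-anti diol C16 methyl ketone (not isolated) | IC[C@@H]1[C@H](C)[C@H](O)[C@@H](C)[C@@H](O1)[C@@H](C)[C@H](O)[C@H](C)[C@@H](O)CCC(C)=O | intermediate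
12 | iodo ether carrying the 1,4-dimethyl-2,8-dioxabicyclo[3.2.1]octan-3-yl group (not isolated) | IC[C@@H]1[C@H](C)[C@H](O)[C@@H](C)[C@@H](O1)[C@@H](C)[C@@H]2O[C@@]3(C)CC[C@H](O3)[C@H]2C | intermediate
13 | vinyl diol (C4=C5, C7 and C9 OH, bicyclic ketal) | C=C[C@H](C)[C@H](O)[C@@H](C)[C@@H](O)[C@@H](C)[C@@H]1O[C@@]2(C)CC[C@H](O2)[C@H]1C | intermediate
14 | (E)-but-2-enal | C/C=C/C=O | starting material
15 | (E)-enal (C3 aldehyde) | O=C/C=C/[C@H](C)[C@H](O)[C@@H](C)[C@@H](O)[C@@H](C)[C@@H]1O[C@@]2(C)CC[C@H](O2)[C@H]1C | intermediate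
16 | ethyl 2-[bis(2,2,2-trifluoroethoxy)phosphoryl]propanoate | CCOC(=O)C(C)P(=O)(OCC(F)(F)F)OCC(F)(F)F | starting material
17 | ethyl (2Z,4E)-dienoate | C/C(=C/C=C/[C@H](C)[C@H](O)[C@@H](C)[C@@H](O)[C@@H](C)[C@@H]1O[C@@]2(C)CC[C@H](O2)[C@H]1C)C(=O)OCC | intermediate
18 | (2Z,4E)-dienamide (saliniketal A) | C/C(=C/C=C/[C@H](C)[C@H](O)[C@@H](C)[C@@H](O)[C@@H](C)[C@@H]1O[C@@]2(C)CC[C@H](O2)[C@H]1C)C(N)=O | intermediate
19 | dimethyl 3-oxopentanedioate | COC(=O)CC(=O)CC(=O)OC | starting material
20 | dimethyl 2-methyl-3-oxopentanedioate (racemic) | COC(=O)CC(=O)C(C)C(=O)OC | intermediate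
21 | methyl 5-methoxy-4-methyl-3,5-bis(trimethylsilyloxy)penta-2,4-dienoate (2Z; ketene acetal geometry mixed) | COC(=O)/C=C(\O[Si](C)(C)C)C(C)=C(OC)O[Si](C)(C)C | intermediate
22 | 2,6-dibromo-1,4-benzoquinone | O=C1C=C(Br)C(=O)C(Br)=C1 | starting material
23 | Diels–Alder cycloadduct (cis-fused, racemic diastereomer mixture, not isolated) | COC(=O)C1C(O[Si](C)(C)C)=C(C)C(OC)(O[Si](C)(C)C)C2(Br)C(=O)C(Br)=CC(=O)C12 | intermediate
24 | methyl 6-bromo-2,4-dihydroxy-3-methyl-5,8-dioxo-5,8-dihydronaphthalene-1-carboxylate | BrC1=CC(=O)c2c(C(=O)OC)c(O)c(C)c(O)c2C1=O | intermediate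
25 | 6-bromo-2,4-dihydroxy-3-methyl-5,8-dioxo-5,8-dihydronaphthalene-1-carboxylic acid | BrC1=CC(=O)c2c(C(=O)O)c(O)c(C)c(O)c2C1=O | intermediate
26 | persilylated 18: 7,9-bis(trimethylsilyl) ether, N,O-bis(trimethylsilyl) imidate (not isolated) | C/C(=C/C=C/[C@H](C)[C@H](O[Si](C)(C)C)[C@@H](C)[C@@H](O[Si](C)(C)C)[C@@H](C)[C@@H]1O[C@@]2(C)CC[C@H](O2)[C@H]1C)C(O[Si](C)(C)C)=N[Si](C)(C)C | intermediate
27 | persilylated 25: trimethylsilyl ester, bis(trimethylsilyl) aryl ether (not isolated) | C[Si](C)(C)OC(=O)c1c(O[Si](C)(C)C)c(C)c(O[Si](C)(C)C)c2C(=O)C(Br)=CC(=O)c12 | intermediate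
28 | silylated coupling product, O-silyl imidate N-bonded to quinone C2 (not isolated) | C/C(=C/C=C/[C@H](C)[C@H](O[Si](C)(C)C)[C@@H](C)[C@@H](O[Si](C)(C)C)[C@@H](C)[C@@H]1O[C@@]2(C)CC[C@H](O2)[C@H]1C)C(O[Si](C)(C)C)=NC1=CC(=O)c2c(C(=O)O[Si](C)(C)C)c(O[Si](C)(C)C)c(C)c(O[Si](C)(C)C)c2C1=O | intermediate
29 | rifsaliniketal | C/C(=C/C=C/[C@H](C)[C@H](O)[C@@H](C)[C@@H](O)[C@@H](C)[C@@H]1O[C@@]2(C)CC[C@H](O2)[C@H]1C)C(=O)NC1=CC(=O)c2c(C(=O)O)c(O)c(C)c(O)c2C1=O | target

## Step count and risks

Total step count: 14. Longest linear sequence: 10 steps (steps 1–9, then step 14); the quinone branch is steps 10–13.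

The three steps most likely to fail:

Step 14 (proposed new N-quinonylation). The risks are cine instead of ipso substitution and Lewis-acid damage to the ketal. The fallback uses known chemistry and makes the amide bond instead; it sets out from 17 and 25 and comes back at 29. Ester 17 is saponified (LiOH, THF/H2O, 0 °C) to the (2Z,4E)-dienoic acid F1. Bromoquinone 25 is treated with NH3 in MeOH, which replaces bromide by addition–elimination and gives the 2-aminonaphthoquinone acid F2. F2 is reduced in the flask with Na2S2O4 to the aminohydroquinone F3, an ordinary electron-rich aniline. F3 is acylated with F1 preactivated by 1-ethyl-3-(3-dimethylaminopropyl)carbodiimide and 1-hydroxy-7-azabenzotriazole (any phenol ester moves O to N) to give the anilide hydroquinone F4, which air reoxidises on work-up to 29.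

Step 5 (decarboxylative Stetter reaction on the β'-hydroxy vinyl ketone). The risks are base-induced 6-endo oxa-Michael closure to a tetrahydropyranone and retro-aldol cleavage. The fallback replaces carbene umpolung by a stoichiometric masked acyl anion at low temperature; it sets out from 8 and comes back at 10. Lithium bis(1-ethoxyvinyl)cuprate (from ethyl vinyl ether, Me3CLi and CuBr·SMe2) with Me3SiCl in THF at −78 °C adds 1,4 to the vinyl ketone, faster than it attacks the primary iodide, to give the enol ether F5. Dilute aqueous oxalic acid then hydrolyses F5 to diketone 10.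

Step 12 (Diels–Alder reaction of the ester-bearing diene). The risks are low reactivity of the push–pull diene terminus and regiochemical leakage from step 11. The fallback uses the well-precedented diene from methyl 2-methyl-3-oxobutanoate and adds the carboxyl afterwards; it sets out from 22 and comes back at 25. 1-Methoxy-2-methyl-1,3-bis(trimethylsilyloxy)buta-1,3-diene F6 reacts with 22 with the same regiochemistry and, after acidic aromatisation, gives 2-bromo-6,8-dihydroxy-7-methyl-1,4-naphthoquinone F7. Formylation at the only free ring position (Cl2CHOMe, TiCl4, CH2Cl2) gives aldehyde F8. Oxidation with NaClO2, NaH2PO4 and 2-methylbut-2-ene gives acid 25.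

Further compounds
F1 | step 14 | (2Z,4E)-dienoic acid | C/C(=C/C=C/[C@H](C)[C@H](O)[C@@H](C)[C@@H](O)[C@@H](C)[C@@H]1O[C@@]2(C)CC[C@H](O2)[C@H]1C)C(=O)O
F2 | step 14 | 6-amino-2,4-dihydroxy-3-methyl-5,8-dioxo-5,8-dihydronaphthalene-1-carboxylic acid | NC1=CC(=O)c2c(C(=O)O)c(O)c(C)c(O)c2C1=O
F3 | step 14 | 6-amino-2,4,5,8-tetrahydroxy-3-methylnaphthalene-1-carboxylic acid | Nc1cc(O)c2c(C(=O)O)c(O)c(C)c(O)c2c1O
F4 | step 14 | anilide of F1 at the hydroquinone level | C/C(=C/C=C/[C@H](C)[C@H](O)[C@@H](C)[C@@H](O)[C@@H](C)[C@@H]1O[C@@]2(C)CC[C@H](O2)[C@H]1C)C(=O)Nc1cc(O)c2c(C(=O)O)c(O)c(C)c(O)c2c1O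
F5 | step 5 | 1-ethoxyvinyl conjugate adduct of 8 (enol ether of 10) | IC[C@@H]1[C@H](C)[C@H](O)[C@@H](C)[C@@H](O1)[C@@H](C)[C@H](O)[C@H](C)C(=O)CCC(=C)OCC
F6 | step 12 | 1-methoxy-2-methyl-1,3-bis(trimethylsilyloxy)buta-1,3-diene | C=C(O[Si](C)(C)C)C(C)=C(OC)O[Si](C)(C)C
F7 | step 12 | 2-bromo-6,8-dihydroxy-7-methyl-1,4-naphthoquinone | BrC1=CC(=O)c2cc(O)c(C)c(O)c2C1=O
F8 | step 12 | 6-bromo-2,4-dihydroxy-3-methyl-5,8-dioxo-5,8-dihydronaphthalene-1-carbaldehyde | BrC1=CC(=O)c2c(C=O)c(O)c(C)c(O)c2C1=O
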